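Start from late times: in the last rows of epsilon and beta the columns move by about the scatter of 0.3 percentage points.

| flask | substrate | reagent | remark | time |
|---|---|---|---|---|
| alpha | 0.30 M | 0.285 M | run made earlier |  |
| epsilon | 0.42 M | 0.285 M | run made earlier |  |
| beta | 0.66 M | 0.285 M | run made earlier |  |
| delta | 0.30 M | 0.57 M | run made earlier |  |
| birch | 0.30 M | 0.285 M | one stirred flow tank at steady state, fed with the mixture as stated, mean residence time 15 h |  |
| cedar | 0.30 M | 0.285 M | everything together in a closed stirred flask, run for 15 h | 15 h |
| ash | 0.30 M (fed, over 7.50 h) | 0.285 M | all but substrate at the start; substrate goes in evenly over 7.50 h, the run ends at 15 h | 15 h |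
| larch | 0.30 M | 0.285 M (fed, over 7.50 h) | a stirred flask in which reagent is dosed at a steady rate over 7.50 h without added volume, worked up at 15 h | 15 h |

- alpha (time / h: target / %, side product / %, over-reaction product / %): 0.500: 40.0, 17.7, 4.0; 1.33: 50.3, 29.6, 10.5; 2.50: 49.0, 32.6, 14.5; 4.00: 46.1, 34.5, 18.2; 5.00: 44.6, 34.8, 19.3; 8.00: 42.2, 35.1, 22.1; 10.0: 41.0, 34.5, 23.5
- epsilon (time / h: target / %, side product / %, over-reaction product / %): 1.50: 57.7, 23.1, 7.7; 3.00: 59.0, 25.5, 9.9; 5.00: 58.0, 25.3, 10.0; 6.00: 58.4, 26.2, 10.4; 8.00: 58.3, 26.1, 10.4; 10.0: 58.3, 26.2, 10.0; 12.0: 58.1, 26.2, 10.5
- beta (time / h: target / %, side product / %, over-reaction product / %): 0.667: 51.3, 11.9, 2.8; 2.00: 69.1, 14.1, 4.2; 3.00: 70.7, 14.2, 4.0; 5.00: 71.0, 14.0, 4.1; 8.00: 70.8, 14.3, 4.0; 10.0: 70.8, 14.4, 4.1; 12.0: 71.2, 14.3, 4.2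
- delta (time / h: target / %, side product / %, over-reaction product / %): 1.00: 29.2, 51.7, 12.6; 2.00: 22.3, 55.6, 21.1; 3.00: 17.4, 55.9, 27.2; 6.00: 8.3, 55.8, 36.1; 12.0: 1.9, 55.7, 41.9

(scatter of a reading: 0.3 percentage points)

- the stated concentrations are those of everything mixed, before any reaction; amounts are the same in each set-up
- the numbers in the tables scatter with a standard deviation of 0.3 percentage points
- steps that have been proposed: substrate + reagent -> intermediate; substrate -> target; reagent + intermediate -> side product; reagent + target -> over-reaction product
- the feed brings no volume worth counting
- the earlier runs were made in a closed, stirred flask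

1. the set-up with the highest share of target in all that became target or side product or over-reaction product, at the outlet or at the end ("none" if the first two lie within 2 percentage points) (birch / cedar / ash / larch / none)
2. share of target in all that became target or side product or over-reaction product, at the outlet or at the end, birch
3. share of target in all that became target or side product or over-reaction product, at the outlet or at the end, cedar
4. share of target in all that became target or side product or over-reaction product, at the outlet or at the end, ash
5. share of target in all that became target or side product or over-reaction product, at the outlet or at the end, larch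

Your first thought is a balance. By the proposed steps, each substrate stands as substrate, intermediate, target, side product or over-reaction product. Intermediate and over-reaction product each cost one reagent, and side product costs two. Subtract the reagent balance from the substrate balance, everything in percent of substrate charged:

target − side product = surplus + reagent left − substrate left

Here the surplus is the fraction of substrate that the reagent charge cannot match mole for mole, 5.00% for the four set-ups asked about.

But epsilon's last row sums to 94.8%, so is the balance broken? No: intermediate still in the flask takes one substrate and one reagent, so it cancels in the subtraction. Epsilon's difference is 32 points against a surplus of 32.1%, and beta's is 57 points against 56.8%.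

Alpha is still moving, though: its target goes from 42.2% at 8.00 h to 41.0% at 10.0 h, where target minus side product stands 1.5 points above its surplus. Cedar is alpha run on, so you place its target between the reading and the floor:

39.5% to 41.0%

The next objection is that in birch, ash and larch side product need not stand where alpha's does, and reagent or substrate may be left, so the balance gives their target only once those terms are estimated.

The forecast names cedar, with birch 35%, cedar 40.6%, ash 37.5% and larch 24%, on the ground that “early reagent-driven branching actually spares target”.

The flask gives cedar, with birch 35.0%, cedar 40.8%, ash 36.5% and larch 20.5%.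

    substrate + reagent → intermediate (k = 0.00150 L mol⁻¹ s⁻¹)
    substrate → target (k = 4.70 × 10⁻⁴ s⁻¹)
    reagent + intermediate → side product (k = 0.00470 L mol⁻¹ s⁻¹)
    reagent + target → over-reaction product (k = 4.90 × 10⁻⁴ L mol⁻¹ s⁻¹)

In larch at 0.388 h, the rate of substrate to target over that of substrate to intermediate stood at 27. Larch ended with less side product than cedar, 4.26% against 35.2%. Its surplus, side product and the 11.8% of reagent left, counted on substrate, add up to 20.5%. A neighbour of larch charged with 0.75 M of substrate has a surplus of 62.0%, and with its 2.80% of side product that makes 64.8%, where the flask gave 64.9%.

The earlier runs and the new flask stem from a simulated flask from invented constants; noise was put on by code.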